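**Plan**

1. Retrosynthesis (decahydroquinoline locants N1, C2–C8a; side chain C1′–C8′): cut the C3–O ester, then N1–C8a (alkene amination onto a C8a=C8 cyclohexene), then C1′–C2′ (alkyl–alkyl coupling), then C4a–C5 and C6–C7 together in one Diels–Alder reaction.
2. Enabling feature: in the carbocycle C4a–C5–C6–C7–C8–C8a the two carbon branches sit on adjacent C4a and C5 and are cis, C6–C8 are bare CH2 groups, and the N-bearing C8a is next to C4a. So C5=C6 with C1′ as an imide carbonyl is an acrylate dienophile, C4a=C8a–C8=C7 is an (E)-1-alkylbutadiene, the cis C4/C1′ relation is the endo outcome, and the new C8a=C8 bond lies where nitrogen must add.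
3. Forward: L-alanine-derived dienyl carbamate → [4+2] builds the carbocycle → C1′ is extended to the full side chain → the piperidine ring closes by amidomercuration → esterification and deprotection.
4. Stereochemistry: C2 from L-alanine; C3 by chelation-controlled ketone reduction; C5 by the chiral copper catalyst and C4a by the endo rule; C8a by cis-fusing trans-diaxial ring closure; C5′ from (R)-2-propyloxirane; the E,E-dienoate from the dienal.

Key step: step 6

Remark: the sense of induction of the copper catalyst is assumed to be that of its cyclopentadiene adduct ((S) at the carbonyl-bearing carbon with the (S,S)-ligand); should a first run show the opposite sense, the (R,R)-ligand is used.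

**Step 1**
Reactants: 1 tert-butyl N-[(2S)-1-[methoxy(methyl)amino]-1-oxopropan-2-yl]carbamate (Boc-L-alanine N-methoxy-N-methylamide)
Product: 2 tert-butyl N-[(2S)-3-oxohex-5-en-2-yl]carbamate
Conditions: CH2=CHCH2MgBr (3 equiv), THF, −78 → −20 °C; cold aq. NH4Cl
Reagents that add atoms: allylmagnesium bromide, C=CC[Mg]Br
Why: Weinreb ketone synthesis, in which the chelated tetrahedral adduct stops the addition at the ketone, and the cold, mildly acidic quench should keep the β,γ-enone unconjugated and C2 (from L-alanine) intact.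

**Step 2**
Reactants: 2 tert-butyl N-[(2S)-3-oxohex-5-en-2-yl]carbamate
Product: 3 tert-butyl N-[(2S,3R)-3-hydroxyhex-5-en-2-yl]carbamate
Conditions: LiAlH(Ot-Bu)3, EtOH, −78 °C
Reagents that add atoms: none
Why: Chelation-controlled hydride reduction of an N-carbamoyl α-amino ketone, in which hydride enters the carbamate/carbonyl chelate from the side of the small C2 hydrogen and should set C3 as the anti (2S,3R) amino alcohol.

**Step 3**
Reactants: 3 tert-butyl N-[(2S,3R)-3-hydroxyhex-5-en-2-yl]carbamate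
Product: 4 tert-butyl N-[(2S,3R)-3-[(tert-butyldimethylsilyl)oxy]hex-5-en-2-yl]carbamate
Conditions: TBSCl, imidazole, DMF, rt → 40 °C
Reagents that add atoms: tert-butyldimethylsilyl chloride, CC(C)(C)[Si](C)(C)Cl
Why: Standard silylation of a secondary alcohol, giving a bulky, weakly nucleophilic ether that should not compete as an internal nucleophile in step 12.

**Step 4**
Reactants: 4 tert-butyl N-[(2S,3R)-3-[(tert-butyldimethylsilyl)oxy]hex-5-en-2-yl]carbamate
Product: 5 tert-butyl N-[(2S,3R,5E)-3-[(tert-butyldimethylsilyl)oxy]-7-oxohept-5-en-2-yl]carbamate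
Conditions: acrolein (5 equiv), second-generation Hoveyda–Grubbs catalyst RuCl2(H2IMes)(=CH-C6H4-2-Oi-Pr) (5 mol%), CH2Cl2, 40 °C
Reagents that add atoms: acrolein, C=CC=O
Why: Olefin cross-metathesis of a terminal alkene with an excess of an electron-poor partner, which should give the (E)-enal with loss of ethene.

**Step 5**
Reactants: 5 tert-butyl N-[(2S,3R,5E)-3-[(tert-butyldimethylsilyl)oxy]-7-oxohept-5-en-2-yl]carbamate
Product: 6 tert-butyl N-[(2S,3R,5E)-3-[(tert-butyldimethylsilyl)oxy]octa-5,7-dien-2-yl]carbamate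
Conditions: Ph3PCH3Br (2.5 equiv), KN(SiMe3)2 (2.4 equiv), THF, −78 → 0 °C
Reagents that add atoms: methyltriphenylphosphonium bromide, C[P+](c1ccccc1)(c1ccccc1)c1ccccc1.[Br-]
Why: Wittig methylenation, in which the unstabilised ylide adds 1,2 to the enal faster than it deprotonates C4, so the (E)-1-substituted butadiene should form with the 5,6-geometry retained.

**Step 6**
Reactants: 6 tert-butyl N-[(2S,3R,5E)-3-[(tert-butyldimethylsilyl)oxy]octa-5,7-dien-2-yl]carbamate; 7 3-(prop-2-enoyl)-1,3-oxazolidin-2-one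
Product: 8 tert-butyl N-[(2S,3R)-3-[(tert-butyldimethylsilyl)oxy]-4-[(1R,6S)-6-(2-oxo-1,3-oxazolidine-3-carbonyl)cyclohex-2-en-1-yl]butan-2-yl]carbamate
Conditions: 7 (2 equiv), [Cu((S,S)-t-Bu-box)](SbF6)2 (10 mol%; t-Bu-box = 2,2′-(propane-2,2-diyl)bis[(4S)-4-tert-butyl-4,5-dihydro-1,3-oxazole]), CH2Cl2, −20 °C → rt
Reagents that add atoms: none
Why: A concerted, asynchronous, normal-demand [4+2] cycloaddition in which imide 7, bound s-cis as a square-planar chelate to divalent copper, meets the s-cis diene so that the unsubstituted diene terminus (C7) bonds to the β-carbon (C6) and the substituted terminus (C4a) to the α-carbon (C5). The closest known reaction type is the bis(oxazoline)copper-catalysed Diels–Alder reaction of 3-acryloyloxazolidin-2-one with 1-substituted butadienes such as piperylene. Only the carbocycle closes, by suprafacial addition of the two-carbon unit across the four-carbon unit (an intermolecular six-membered annulation), and it leaves the C8a=C8 double bond that step 12 needs. C5 is set by the ligand, whose tert-butyl groups block one face of the chelated dienophile, which should give (S) at the carbonyl-bearing carbon as in the cyclopentadiene case; C4a is set by the endo transition state, which places the outside substituent of the (E)-diene (C4) cis to the acyl group. The step needs "ortho" regioselectivity, secured by the match of the largest HOMO coefficient at C7 of a 1-alkyl diene with the largest LUMO coefficient at the β-carbon of the copper-bound imide; it also needs endo over exo selectivity and catalyst over substrate control, the latter secured by the distance of the diene stereocentres (C3 is two bonds from C4a). The carbamate and silyl ether are expected to be spectators, and the dienophile is used in excess because the diene is the valuable partner.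

**Step 7**
Reactants: 8 tert-butyl N-[(2S,3R)-3-[(tert-butyldimethylsilyl)oxy]-4-[(1R,6S)-6-(2-oxo-1,3-oxazolidine-3-carbonyl)cyclohex-2-en-1-yl]butan-2-yl]carbamate
Product: 9 tert-butyl N-[(2S,3R)-3-[(tert-butyldimethylsilyl)oxy]-4-[(1R,6S)-6-(hydroxymethyl)cyclohex-2-en-1-yl]butan-2-yl]carbamate
Conditions: LiBH4 (2 equiv), H2O (1 equiv), Et2O/THF, 0 °C
Reagents that add atoms: none
Why: Reductive cleavage of an N-acyloxazolidinone at the more electrophilic exocyclic carbonyl, which should give the primary alcohol (C1′) without touching the carbamate and without epimerising C5.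

**Step 8**
Reactants: 9 tert-butyl N-[(2S,3R)-3-[(tert-butyldimethylsilyl)oxy]-4-[(1R,6S)-6-(hydroxymethyl)cyclohex-2-en-1-yl]butan-2-yl]carbamate
Product: 10 tert-butyl N-[(2S,3R)-3-[(tert-butyldimethylsilyl)oxy]-4-[(1R,6S)-6-(iodomethyl)cyclohex-2-en-1-yl]butan-2-yl]carbamate
Conditions: PPh3, imidazole, I2 (premixed), CH2Cl2, 0 °C → rt, dark
Reagents that add atoms: iodine, II
Why: Appel-type iodination of a primary alcohol through the alkoxyphosphonium ion, with iodine consumed by the phosphine before the substrate is added so that the ring alkene is not iodinated.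

**Step 9**
Reactants: 11 (2R)-2-propyloxirane
Product: 12 (4R)-hept-1-en-4-ol
Conditions: CH2=CHMgBr (1.5 equiv), CuI (10 mol%), THF, −40 → 0 °C
Reagents that add atoms: vinylmagnesium bromide, C=C[Mg]Br
Why: Copper-catalysed epoxide opening at the unsubstituted carbon, which leaves the C–O stereocentre (the later C5′) untouched.

**Step 10**
Reactants: 12 (4R)-hept-1-en-4-ol
Product: 13 (4R)-4-(tert-butoxy)hept-1-ene
Conditions: Boc2O (2.3 equiv), Mg(ClO4)2 (10 mol%), CH2Cl2, 40 °C
Reagents that add atoms: di-tert-butyl dicarbonate, CC(C)(C)OC(=O)OC(=O)OC(C)(C)C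
Why: Lewis-acid-catalysed tert-butylation of an alcohol by decarboxylative collapse of the mixed carbonate, giving an ether that survives base, fluoride and the coupling and falls off with Boc in the last step.

**Step 11**
Reactants: 10 tert-butyl N-[(2S,3R)-3-[(tert-butyldimethylsilyl)oxy]-4-[(1R,6S)-6-(iodomethyl)cyclohex-2-en-1-yl]butan-2-yl]carbamate; 13 (4R)-4-(tert-butoxy)hept-1-ene
Product: 15 tert-butyl N-[(2S,3R)-4-[(1S,6S)-6-[(5R)-5-(tert-butoxy)octyl]cyclohex-2-en-1-yl]-3-[(tert-butyldimethylsilyl)oxy]butan-2-yl]carbamate, via alkylborane 14 (not isolated)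
Conditions: 13 (1.9 equiv), 9-BBN-H (1.8 equiv), THF, rt; then 10, NiCl2(MeOCH2CH2OMe) (6 mol%), trans-N,N′-dimethylcyclohexane-1,2-diamine (8 mol%), KOt-Bu, i-BuOH, dioxane, rt
Reagents that add atoms: none
Why: Anti-Markovnikov hydroboration of the terminal alkene followed by a nickel/diamine-catalysed alkyl–alkyl Suzuki–Miyaura coupling, a reaction type that tolerates β-hydrogens, β-branching, carbamates and silyl ethers; the alkene is kept in slight excess over the borane so that no B–H is left to attack the ring alkene.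

**Step 12**
Reactants: 15 tert-butyl N-[(2S,3R)-4-[(1S,6S)-6-[(5R)-5-(tert-butoxy)octyl]cyclohex-2-en-1-yl]-3-[(tert-butyldimethylsilyl)oxy]butan-2-yl]carbamate
Product: 17 tert-butyl (2S,3R,4aS,5S,8aR)-5-[(5R)-5-(tert-butoxy)octyl]-3-[(tert-butyldimethylsilyl)oxy]-2-methyloctahydroquinoline-1(2H)-carboxylate, via organomercury trifluoroacetate 16 (not isolated)
Conditions: Hg(OCOCF3)2 (1.2 equiv), CH3NO2, 0 °C → rt; then NaBH4, aq. NaOH, THF, −20 → 0 °C
Reagents that add atoms: none
Why: Intramolecular amidomercuration–demercuration, in which the carbamate nitrogen opens the mercurinium ion at C8a in the 6-exo, trans-diaxial mode and, being tethered to C4a, can only arrive cis to C4, so the cis ring fusion and (8aS) should result before NaBH4 replaces mercury at C8 by hydrogen.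

**Step 13**
Reactants: 17 tert-butyl (2S,3R,4aS,5S,8aR)-5-[(5R)-5-(tert-butoxy)octyl]-3-[(tert-butyldimethylsilyl)oxy]-2-methyloctahydroquinoline-1(2H)-carboxylate
Product: 18 tert-butyl (2S,3R,4aS,5S,8aR)-5-[(5R)-5-(tert-butoxy)octyl]-3-hydroxy-2-methyloctahydroquinoline-1(2H)-carboxylate
Conditions: Bu4NF, THF, rt → 45 °C
Reagents that add atoms: none
Why: Fluoride desilylation, which frees only the C3 hydroxyl because the carbamate and the tert-butyl ether are inert to fluoride.

**Step 14**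
Reactants: 19 (2E,4E)-octa-2,4-dienal
Product: 20 (2E,4E)-octa-2,4-dienoic acid
Conditions: NaClO2, NaH2PO4, 2-methylbut-2-ene, t-BuOH/H2O, 0 °C → rt
Reagents that add atoms: sodium chlorite, [Na+].[O-]Cl=O
Why: Pinnick oxidation, in which chlorous acid oxidises the aldehyde and the alkene scavenger removes hypochlorous acid, so the E,E-diene should be preserved.

**Step 15**
Reactants: 18 tert-butyl (2S,3R,4aS,5S,8aR)-5-[(5R)-5-(tert-butoxy)octyl]-3-hydroxy-2-methyloctahydroquinoline-1(2H)-carboxylate; 20 (2E,4E)-octa-2,4-dienoic acid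
Product: 22 tert-butyl (2S,3R,4aS,5S,8aR)-5-[(5R)-5-(tert-butoxy)octyl]-2-methyl-3-{[(2E,4E)-octa-2,4-dienoyl]oxy}octahydroquinoline-1(2H)-carboxylate, via mixed anhydride 21 (not isolated)
Conditions: 20, 2,4,6-trichlorobenzoyl chloride, Et3N, toluene, rt; then 18, DMAP, toluene, rt → 40 °C
Reagents that add atoms: none
Why: Yamaguchi esterification, which acylates the hindered C3 hydroxyl at oxygen with retention at C3 and should leave the diene geometry intact.

**Step 16**
Reactants: 22 tert-butyl (2S,3R,4aS,5S,8aR)-5-[(5R)-5-(tert-butoxy)octyl]-2-methyl-3-{[(2E,4E)-octa-2,4-dienoyl]oxy}octahydroquinoline-1(2H)-carboxylate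
Product: 23 lepadin H, (2S,3R,4aS,5S,8aR)-5-[(5R)-5-hydroxyoctyl]-2-methyldecahydroquinolin-3-yl (2E,4E)-octa-2,4-dienoate
Conditions: CF3CO2H/CH2Cl2 (1:1), 0 °C → rt; aq. NaHCO3
Reagents that add atoms: none
Why: Acidolysis of the tert-butyl carbamate and the tert-butyl ether in one operation, under which the dienoate ester is stable and the protonated nitrogen cannot take over the acyl group; the mild basic work-up should give the free base.

**Compound list**

1 | tert-butyl N-[(2S)-1-[methoxy(methyl)amino]-1-oxopropan-2-yl]carbamate | C[C@H](NC(=O)OC(C)(C)C)C(=O)N(C)OC | starting material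
2 | tert-butyl N-[(2S)-3-oxohex-5-en-2-yl]carbamate | C[C@H](NC(=O)OC(C)(C)C)C(=O)CC=C | intermediate
3 | tert-butyl N-[(2S,3R)-3-hydroxyhex-5-en-2-yl]carbamate | C[C@H](NC(=O)OC(C)(C)C)[C@H](O)CC=C | intermediate
4 | tert-butyl N-[(2S,3R)-3-[(tert-butyldimethylsilyl)oxy]hex-5-en-2-yl]carbamate | C[C@H](NC(=O)OC(C)(C)C)[C@H](O[Si](C)(C)C(C)(C)C)CC=C | intermediate
5 | tert-butyl N-[(2S,3R,5E)-3-[(tert-butyldimethylsilyl)oxy]-7-oxohept-5-en-2-yl]carbamate | C[C@H](NC(=O)OC(C)(C)C)[C@H](O[Si](C)(C)C(C)(C)C)C/C=C/C=O | intermediate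
6 | tert-butyl N-[(2S,3R,5E)-3-[(tert-butyldimethylsilyl)oxy]octa-5,7-dien-2-yl]carbamate | C[C@H](NC(=O)OC(C)(C)C)[C@H](O[Si](C)(C)C(C)(C)C)C/C=C/C=C | intermediate
7 | 3-(prop-2-enoyl)-1,3-oxazolidin-2-one | C=CC(=O)N1CCOC1=O | starting material
8 | tert-butyl N-[(2S,3R)-3-[(tert-butyldimethylsilyl)oxy]-4-[(1R,6S)-6-(2-oxo-1,3-oxazolidine-3-carbonyl)cyclohex-2-en-1-yl]butan-2-yl]carbamate | C[C@H](NC(=O)OC(C)(C)C)[C@H](O[Si](C)(C)C(C)(C)C)C[C@@H]1C=CCC[C@@H]1C(=O)N1CCOC1=O | intermediate
9 | tert-butyl N-[(2S,3R)-3-[(tert-butyldimethylsilyl)oxy]-4-[(1R,6S)-6-(hydroxymethyl)cyclohex-2-en-1-yl]butan-2-yl]carbamate | C[C@H](NC(=O)OC(C)(C)C)[C@H](O[Si](C)(C)C(C)(C)C)C[C@@H]1C=CCC[C@@H]1CO | intermediate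
10 | tert-butyl N-[(2S,3R)-3-[(tert-butyldimethylsilyl)oxy]-4-[(1R,6S)-6-(iodomethyl)cyclohex-2-en-1-yl]butan-2-yl]carbamate | C[C@H](NC(=O)OC(C)(C)C)[C@H](O[Si](C)(C)C(C)(C)C)C[C@@H]1C=CCC[C@@H]1CI | intermediate
11 | (2R)-2-propyloxirane | CCC[C@@H]1CO1 | starting material
12 | (4R)-hept-1-en-4-ol | C=CC[C@H](O)CCC | intermediate
13 | (4R)-4-(tert-butoxy)hept-1-ene | C=CC[C@H](OC(C)(C)C)CCC | intermediate
14 | 9-[(4R)-4-(tert-butoxy)heptyl]-9-borabicyclo[3.3.1]nonane | CCC[C@@H](OC(C)(C)C)CCCB1C2CCCC1CCC2 | intermediate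
15 | tert-butyl N-[(2S,3R)-4-[(1S,6S)-6-[(5R)-5-(tert-butoxy)octyl]cyclohex-2-en-1-yl]-3-[(tert-butyldimethylsilyl)oxy]butan-2-yl]carbamate | C[C@H](NC(=O)OC(C)(C)C)[C@H](O[Si](C)(C)C(C)(C)C)C[C@@H]1C=CCC[C@@H]1CCCC[C@H](OC(C)(C)C)CCC | intermediate
16 | tert-butyl (2S,3R,4aS,5S,8S,8aS)-5-[(5R)-5-(tert-butoxy)octyl]-3-[(tert-butyldimethylsilyl)oxy]-2-methyl-8-[(trifluoroacetoxy)mercurio]octahydroquinoline-1(2H)-carboxylate | CC(C)(C)[Si](C)(C)O[C@@H]1C[C@H]2[C@@H](CCCC[C@H](OC(C)(C)C)CCC)CC[C@H]([Hg]OC(=O)C(F)(F)F)[C@H]2N(C(=O)OC(C)(C)C)[C@H]1C | intermediate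
17 | tert-butyl (2S,3R,4aS,5S,8aR)-5-[(5R)-5-(tert-butoxy)octyl]-3-[(tert-butyldimethylsilyl)oxy]-2-methyloctahydroquinoline-1(2H)-carboxylate | CC(C)(C)[Si](C)(C)O[C@@H]1C[C@H]2[C@@H](CCCC[C@H](OC(C)(C)C)CCC)CCC[C@H]2N(C(=O)OC(C)(C)C)[C@H]1C | intermediate
18 | tert-butyl (2S,3R,4aS,5S,8aR)-5-[(5R)-5-(tert-butoxy)octyl]-3-hydroxy-2-methyloctahydroquinoline-1(2H)-carboxylate | O[C@@H]1C[C@H]2[C@@H](CCCC[C@H](OC(C)(C)C)CCC)CCC[C@H]2N(C(=O)OC(C)(C)C)[C@H]1C | intermediate
19 | (2E,4E)-octa-2,4-dienal | CCC/C=C/C=C/C=O | starting material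
20 | (2E,4E)-octa-2,4-dienoic acid | CCC/C=C/C=C/C(=O)O | intermediate
21 | (2E,4E)-octa-2,4-dienoic 2,4,6-trichlorobenzoic anhydride | CCC/C=C/C=C/C(=O)OC(=O)c1c(Cl)cc(Cl)cc1Cl | intermediate
22 | tert-butyl (2S,3R,4aS,5S,8aR)-5-[(5R)-5-(tert-butoxy)octyl]-2-methyl-3-{[(2E,4E)-octa-2,4-dienoyl]oxy}octahydroquinoline-1(2H)-carboxylate | CCC/C=C/C=C/C(=O)O[C@@H]1C[C@H]2[C@@H](CCCC[C@H](OC(C)(C)C)CCC)CCC[C@H]2N(C(=O)OC(C)(C)C)[C@H]1C | intermediate
23 | lepadin H, (2S,3R,4aS,5S,8aR)-5-[(5R)-5-hydroxyoctyl]-2-methyldecahydroquinolin-3-yl (2E,4E)-octa-2,4-dienoate | CCC/C=C/C=C/C(=O)O[C@@H]1C[C@H]2[C@@H](CCCC[C@H](O)CCC)CCC[C@H]2N[C@H]1C | target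

**Step count and risks**

Total: 16 steps. Longest linear sequence: 13 steps (steps 1–8, 11, 12, 13, 15, 16).

Steps most likely to fail:

Step 12. The ring closure may stall: the carbamate nitrogen is a weak nucleophile, it must approach C8a axially past the axial C1′ chain, and allylic strain builds between Boc and the C2 methyl. Meanwhile the trifluoroacetic acid set free may erode the Boc group or the silyl ether. The fallback sets out from 15 and returns at 17. Boc is removed first (HCl in dioxane, 0 °C, stopped before the tert-butyl ether is attacked) to give (2S,3R)-4-[(1S,6S)-6-[(5R)-5-(tert-butoxy)octyl]cyclohex-2-en-1-yl]-3-[(tert-butyldimethylsilyl)oxy]butan-2-amine F1. The much more nucleophilic primary amine is then closed with Hg(OAc)2 in THF to the C8-acetoxymercurio cis-fused amine F2. This is reduced in the same flask (NaBH4, aq. NaOH) to (2S,3R,4aS,5S,8aR)-5-[(5R)-5-(tert-butoxy)octyl]-3-[(tert-butyldimethylsilyl)oxy]-2-methyldecahydroquinoline F3, and Boc2O/Et3N gives 17.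

Step 11. Coupling at the β-branched primary iodide may be slow, so that β-hydride elimination, reduction of the iodide or loss of the borane compete. The fallback replaces the nickel/boron cross-coupling by a copper-catalysed displacement of a sulfonate by a Grignard reagent; it sets out from 9 and 13 and returns at 15. Alcohol 9 is converted (TsCl, pyridine) into [(1S,2R)-2-[(2R,3S)-3-[(tert-butoxycarbonyl)amino]-2-[(tert-butyldimethylsilyl)oxy]butyl]cyclohex-3-en-1-yl]methyl 4-methylbenzenesulfonate F4. Alkene 13 is converted (Cp2Zr(H)Cl, then N-bromosuccinimide) into (4R)-1-bromo-4-(tert-butoxy)heptane F5 and then (Mg, THF) into [(4R)-4-(tert-butoxy)heptyl]magnesium bromide F6. F6 (2.5 equiv, one being consumed by the N–H) and F4 with Li2CuCl4 (5 mol%) in THF at −20 → 0 °C should give 15.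

Step 6. Endo/exo and facial selectivity may be insufficient, or the cycloaddition may be slow if the carbamate ties up the copper catalyst. The fallback moves stereocontrol from the catalyst to a covalently bound auxiliary; it sets out from 6 and returns at 9. (4R)-4-Benzyl-1,3-oxazolidin-2-one is acylated (n-BuLi, acryloyl chloride) to (4R)-4-benzyl-3-(prop-2-enoyl)-1,3-oxazolidin-2-one F7. By the chelated s-cis model its benzyl group shields the same dienophile face as the (S,S)-catalyst. Cycloaddition with 6 promoted by Et2AlCl (2.5 equiv, one being held by the carbamate) in CH2Cl2 at −78 °C should give tert-butyl N-[(2S,3R)-4-[(1R,6S)-6-[(4R)-4-benzyl-2-oxo-1,3-oxazolidine-3-carbonyl]cyclohex-2-en-1-yl]-3-[(tert-butyldimethylsilyl)oxy]butan-2-yl]carbamate F8. LiBH4 then cleaves the auxiliary and gives 9.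

**Further compounds**

F1 | step 12 | (2S,3R)-4-[(1S,6S)-6-[(5R)-5-(tert-butoxy)octyl]cyclohex-2-en-1-yl]-3-[(tert-butyldimethylsilyl)oxy]butan-2-amine | C[C@H](N)[C@H](O[Si](C)(C)C(C)(C)C)C[C@@H]1C=CCC[C@@H]1CCCC[C@H](OC(C)(C)C)CCC
F2 | step 12 | (2S,3R,4aS,5S,8S,8aS)-8-(acetoxymercurio)-5-[(5R)-5-(tert-butoxy)octyl]-3-[(tert-butyldimethylsilyl)oxy]-2-methyldecahydroquinoline | CC(C)(C)[Si](C)(C)O[C@@H]1C[C@H]2[C@@H](CCCC[C@H](OC(C)(C)C)CCC)CC[C@H]([Hg]OC(C)=O)[C@H]2N[C@H]1C
F3 | step 12 | (2S,3R,4aS,5S,8aR)-5-[(5R)-5-(tert-butoxy)octyl]-3-[(tert-butyldimethylsilyl)oxy]-2-methyldecahydroquinoline | CC(C)(C)[Si](C)(C)O[C@@H]1C[C@H]2[C@@H](CCCC[C@H](OC(C)(C)C)CCC)CCC[C@H]2N[C@H]1C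
F4 | step 11 | [(1S,2R)-2-[(2R,3S)-3-[(tert-butoxycarbonyl)amino]-2-[(tert-butyldimethylsilyl)oxy]butyl]cyclohex-3-en-1-yl]methyl 4-methylbenzenesulfonate | C[C@H](NC(=O)OC(C)(C)C)[C@H](O[Si](C)(C)C(C)(C)C)C[C@@H]1C=CCC[C@@H]1COS(=O)(=O)c1ccc(C)cc1
F5 | step 11 | (4R)-1-bromo-4-(tert-butoxy)heptane | CCC[C@@H](OC(C)(C)C)CCCBr
F6 | step 11 | [(4R)-4-(tert-butoxy)heptyl]magnesium bromide | CCC[C@@H](OC(C)(C)C)CCC[Mg]Br
F7 | step 6 | (4R)-4-benzyl-3-(prop-2-enoyl)-1,3-oxazolidin-2-one | C=CC(=O)N1[C@H](Cc2ccccc2)COC1=O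
F8 | step 6 | tert-butyl N-[(2S,3R)-4-[(1R,6S)-6-[(4R)-4-benzyl-2-oxo-1,3-oxazolidine-3-carbonyl]cyclohex-2-en-1-yl]-3-[(tert-butyldimethylsilyl)oxy]butan-2-yl]carbamate | C[C@H](NC(=O)OC(C)(C)C)[C@H](O[Si](C)(C)C(C)(C)C)C[C@@H]1C=CCC[C@@H]1C(=O)N1[C@H](Cc2ccccc2)COC1=O
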